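**Retrosynthetic overview** (germacrane numbering: ring C1–C10, lactone C11/C12, methyls C13–C15)
1. Target 24 ⇐ diol 22 by twofold angeloylation (O6, O11); 22 ⇐ 21 by hydroxyl-directed epoxidation of the Z-C4=C5 olefin on the ring.
2. Key disconnection: the C1–C10 bond of the 1,10-oxirane. 21 ⇐ open-chain sulfonium salt 18 by an intramolecular sulfonium-ylide (Corey–Chaykovsky-type) epoxidation that closes the ten-membered carbocycle and the oxirane and sets C1 and C10 in one operation.
3. Enabling feature: C10 is a fully substituted oxirane carbon carrying the C14 methyl and the C9 methylene (retron of a methyl ketone); C1 is an oxirane CH next to the C2 methylene (retron of a primary sulfonium ylide); the trans-fused γ-lactone (C7, C8, O, C12, C11) and the Z-C4=C5 olefin fold the C1–C10 chain.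
4. Chain assembly: C6–C7 by auxiliary-controlled anti-aldol of the (R)-citramalic acid-derived acyl thiazolidinethione 9 (C7, C8, C11–C13) with Z-enal 5 (C1–C6, C15); C8 by 1,3-anti reduction; C9, C10, C14 from an allyl Grignard reagent and Wacker oxidation.
5. Ring order: γ-lactone (step 10), then ten-membered ring with the 1,10-oxirane (step 14), then the 4,5-oxirane (step 15).

Key step: step 14

Assumption: the SMILES is taken as written, i.e. (1R,4R,5S,6S,7S,8R,10S,11R) with both oxiranes cis-fused to the ten-membered ring (C2/C9 syn and C3/C6 syn), which is the bis-epoxide of a (1(10)Z,4Z)-germacradiene.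

**Route**

Step 1
Reactants: 1 5-chloropent-1-yne
Product: 2 ethyl 6-chlorohex-2-ynoate
Conditions: n-BuLi, THF, −78 °C; ClCO2Et, −78 → 0 °C
Reagents that add atoms: ethyl chloroformate, CCOC(=O)Cl
Why: C-acylation of a lithium acetylide with a chloroformate is a standard ynoate synthesis, and the primary chloride does not react with the acetylide at −78 °C.

Step 2
Reactants: 2 ethyl 6-chlorohex-2-ynoate
Product: 3 ethyl (2Z)-6-chloro-3-methylhex-2-enoate
Conditions: Me2CuLi (from MeLi, CuI), THF, −78 °C; MeOH, −78 °C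
Reagents that add atoms: lithium dimethylcuprate, [Li+].C[Cu-]C
Why: syn-carbocupration (conjugate addition) of the ynoate and protonation of the vinylcopper at −78 °C, before it can equilibrate through the allenoate, should place the new methyl (C15) and the vinyl hydrogen cis and so give the Z-olefin that becomes C4=C5.

Step 3
Reactants: 3 ethyl (2Z)-6-chloro-3-methylhex-2-enoate
Product: 4 (2Z)-6-chloro-3-methylhex-2-en-1-ol
Conditions: i-Bu2AlH (2.2 equiv), CH2Cl2, −78 °C; aq. Rochelle salt
Reagents that add atoms: none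
Why: 1,2-reduction of the enoate with i-Bu2AlH leaves the olefin geometry and the alkyl chloride untouched.

Step 4
Reactants: 4 (2Z)-6-chloro-3-methylhex-2-en-1-ol
Product: 5 (2Z)-6-chloro-3-methylhex-2-enal
Conditions: MnO2 (excess), CH2Cl2, rt
Reagents that add atoms: none
Why: allylic oxidation with MnO2 is neutral and mild, so the Z-enal should form without isomerisation to the E-isomer.

Step 5
Reactants: 6 (R)-citramalic acid
Product: 7 2-[(4R)-2,2,4-trimethyl-5-oxo-1,3-dioxolan-4-yl]acetic acid
Conditions: Me2C(OMe)2, PPTS (cat.), acetone, rt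
Reagents that add atoms: 2,2-dimethoxypropane, COC(C)(C)OC
Why: acid-catalysed transacetalisation ties only the α-hydroxy acid into the five-membered dioxolanone, which frees the CH2CO2H arm and carries the C11 stereocentre unchanged from the chiral pool.

Step 6
Reactants: 7 dioxolanone acid; 8 (4R)-4-benzyl-1,3-thiazolidine-2-thione
Product: 9 (4R)-4-benzyl-3-{2-[(4R)-2,2,4-trimethyl-5-oxo-1,3-dioxolan-4-yl]acetyl}-1,3-thiazolidine-2-thione
Conditions: EDC·HCl, DMAP (cat.), CH2Cl2, 0 °C → rt
Reagents that add atoms: none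
Why: carbodiimide (Steglich-type) N-acylation of the thiazolidinethione touches no stereocentre.

Step 7
Reactants: 9 acyl thiazolidinethione; 5 (2Z)-6-chloro-3-methylhex-2-enal
Product: 11 (4R)-4-benzyl-3-{(2S,3R,4Z)-8-chloro-3-hydroxy-5-methyl-2-[(4R)-2,2,4-trimethyl-5-oxo-1,3-dioxolan-4-yl]oct-4-enoyl}-1,3-thiazolidine-2-thione, via trimethylsilyl ether 10 (not isolated)
Conditions: MgBr2·OEt2 (10 mol %), Et3N, Me3SiCl, EtOAc, rt; then 1 M HCl, THF
Reagents that add atoms: chlorotrimethylsilane, C[Si](C)(C)Cl (its silyl group is present only in 10)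
Why: magnesium-halide-catalysed anti-aldol of an N-acylthiazolidinethione with a non-enolisable enal under silyl trapping, in which the (4R)-benzyl auxiliary should fix C7 and the open transition state the anti C6 carbinol (both as in the target), C11 being a spectator.

Step 8
Reactants: 11 anti-aldol adduct
Product: 12 (2S,3R,4Z)-8-chloro-3-hydroxy-N-methoxy-N,5-dimethyl-2-[(4R)-2,2,4-trimethyl-5-oxo-1,3-dioxolan-4-yl]oct-4-enamide
Conditions: MeONHMe·HCl, imidazole, CH2Cl2, rt
Reagents that add atoms: N,O-dimethylhydroxylamine hydrochloride, CNOC.Cl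
Why: direct aminolysis of the activated thioimide gives the Weinreb amide and returns the auxiliary under conditions that should leave the dioxolanone and both new stereocentres alone.

Step 9
Reactants: 12 Weinreb amide
Product: 13 (5R)-5-[(5S,6R,7Z)-11-chloro-6-hydroxy-8-methyl-4-oxoundeca-1,7-dien-5-yl]-2,2,5-trimethyl-1,3-dioxolan-4-one
Conditions: allylMgBr (3.5 equiv), THF, −78 °C; AcOH, −78 °C
Reagents that add atoms: allylmagnesium bromide, C=CC[Mg]Br
Why: Grignard addition to a Weinreb amide stops at the chelated tetrahedral intermediate, so the β,γ-unsaturated ketone is released only on cold acidic quench, which limits conjugation and C7 epimerisation.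

Step 10
Reactants: 13 allyl ketone
Product: 15 (3R,4R,5R)-4-[(1R,2Z)-6-chloro-1-hydroxy-3-methylhex-2-en-1-yl]-3-hydroxy-3-methyl-5-(prop-2-en-1-yl)oxolan-2-one, via anti-1,3-diol 14 (not isolated)
Conditions: Me4NBH(OAc)3, MeCN/AcOH (1:1), −30 °C; work-up; DBU (20 mol %), CH2Cl2, rt
Reagents that add atoms: none
Why: Evans–Saksena reduction delivers hydride intramolecularly from the O6-bound acetoxyborohydride and should set C8 1,3-anti to C6, after which reversible base-catalysed transesterification of the dioxolanone funnels the diol to the thermodynamic 8,12-γ-lactone (ring substituents alternately trans, whereas the 6,12-isomer would be all-cis) with loss of acetone.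

Step 11
Reactants: 15 allyl lactone diol
Product: 16 (3R,4R,5R)-4-[(1R,2Z)-6-chloro-1-hydroxy-3-methylhex-2-en-1-yl]-3-hydroxy-3-methyl-5-(2-oxopropyl)oxolan-2-one
Conditions: PdCl2 (10 mol %), CuCl, O2 (1 atm), DMF/H2O (7:1), rt
Reagents that add atoms: water, O
Why: Tsuji–Wacker oxidation is selective for the monosubstituted olefin over the trisubstituted C4=C5 olefin and gives the Markovnikov methyl ketone (C10, C14).

Step 12
Reactants: 16 keto chloride
Product: 17 (3R,4R,5R)-3-hydroxy-4-[(1R,2Z)-1-hydroxy-6-iodo-3-methylhex-2-en-1-yl]-3-methyl-5-(2-oxopropyl)oxolan-2-one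
Conditions: NaI, acetone, reflux
Reagents that add atoms: sodium iodide, [Na+].[I-]
Why: Finkelstein exchange (SN2) at the primary chloride runs under neutral conditions that the β-acyloxy ketone tolerates.

Step 13
Reactants: 17 keto iodide
Product: 18 {(4Z,6R)-6-hydroxy-6-[(2R,3R,4R)-4-hydroxy-4-methyl-5-oxo-2-(2-oxopropyl)oxolan-3-yl]-4-methylhex-4-en-1-yl}diphenylsulfonium trifluoromethanesulfonate
Conditions: Ph2S (10 equiv), AgOSO2CF3, CH2Cl2, 0 °C → rt, dark
Reagents that add atoms: diphenyl sulfide, c1ccc(Sc2ccccc2)cc1; silver trifluoromethanesulfonate, [Ag+].[O-]S(=O)(=O)C(F)(F)F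
Why: silver-assisted S-alkylation of diphenyl sulfide by a primary iodide is the standard entry to alkyl(diphenyl)sulfonium salts, and the large excess of sulfide should outrun participation by the olefin or the hydroxyls.

Step 14
Reactants: 18 sulfonium triflate
Product: 21 (1R,6R,7R,8R,10S,11R,4Z)-1,10-epoxy-6,11-dihydroxygermacr-4-en-12,8-olide, via sulfonium ylide 19 (not isolated), via betaine 20 (not isolated)
Conditions: phosphazene base P2-Et, EtN=P(NMe2)2–N=P(NMe2)3 (1.1 equiv), CH2Cl2, −78 °C, slow addition of 18 (final 1 mM); −78 → −20 °C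
Reagents that add atoms: none
Why: Proposed new method: the phosphazene base, whose strength lies between the acidity of the sulfonium α-CH and that of the hydroxyls and the ketone α-CH, should deprotonate only C1 to ylide 19, which adds to the C10 methyl ketone in a 10-exo-trig closure of the carbocycle (betaine 20) and then expels Ph2S by 3-exo-tet attack of the C10 alkoxide on C1 to close the oxirane; the closest known reactions are the Corey–Chaykovsky epoxidation of ketones with alkyl(diphenyl)sulfonium ylides, its intramolecular variants that give epoxide-fused five- to seven-membered rings, and ylide–carbonyl (Wittig-type) and chromium-mediated carbonyl-addition closures of macrocycles and ten-membered germacranolide rings. Ring closure is favoured because the trans-fused butanolide and the Z-C4=C5 olefin already fold the C1–C10 chain, and slow addition at about 1 mM keeps the ylide concentration low against oligomerisation. C1 and C10 are set in the addition step: the tether should only span a betaine that leads to the cis-fused oxirane (C2 and C9 syn), because a trans-fused oxirane in a ring that already holds a Z-olefin and a trans-lactone is much more strained. Face selection at C10 is expected from the C8–C9–C10 segment, in which the C14 methyl avoids the syn-pentane contact with the lactone C8–O bond so that the carbonyl oxygen points to the α-face (10S, and 1R after the displacement). The step needs chemoselective ylide formation next to two free hydroxyls and a β-acyloxy ketone, secured by the matched base strength and −78 °C (C9–H stays untouched, so no E1cB opening of the lactone), and it needs this facial selectivity, which is its least secure element.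

Step 15
Reactants: 21 macrocyclic epoxy diol
Product: 22 (1R,4R,5S,6S,7R,8R,10S,11R)-1,10:4,5-diepoxy-6,11-dihydroxygermacran-12,8-olide
Conditions: VO(acac)2 (5 mol %), t-BuOOH (decane), CH2Cl2, 0 °C
Reagents that add atoms: tert-butyl hydroperoxide, CC(C)(C)OO
Why: hydroxyl-directed epoxidation by the O6-bound vanadium alkylperoxide, which in medium-ring Z-allylic alcohols delivers oxygen to the face syn to the hydroxyl and should give the cis-4,5-oxirane (4R,5S) while the lactone and the 1,10-oxirane stay inert.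

Step 16
Reactants: 22 diepoxy diol; 23 angelic acid
Product: 24 (1R,4R,5S,6S,7S,8R,10S,11R)-6,11-bis(angeloyloxy)-1,10:4,5-diepoxygermacran-12,8-olide
Conditions: 23 (6 equiv), 2,4,6-trichlorobenzoyl chloride, Et3N, toluene, rt; then 22, DMAP (cat.), 80 °C
Reagents that add atoms: none
Why: Yamaguchi-type acylation with the preformed mixed anhydride should esterify the secondary C6 hydroxyl and the tertiary α-hydroxy-lactone C11 hydroxyl, and preforming the anhydride with only catalytic DMAP is meant to avoid Z→E isomerisation to the tiglate.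

**Compound list**
1 | 5-chloropent-1-yne | C#CCCCCl | starting material
2 | ethyl 6-chlorohex-2-ynoate | CCOC(=O)C#CCCCCl | intermediate
3 | ethyl (2Z)-6-chloro-3-methylhex-2-enoate | CCOC(=O)/C=C(C)\CCCCl | intermediate
4 | (2Z)-6-chloro-3-methylhex-2-en-1-ol | OC/C=C(C)\CCCCl | intermediate
5 | (2Z)-6-chloro-3-methylhex-2-enal | O=C/C=C(C)\CCCCl | intermediate
6 | (R)-citramalic acid [(2R)-2-hydroxy-2-methylbutanedioic acid] | C[C@@](O)(CC(=O)O)C(=O)O | starting material
7 | 2-[(4R)-2,2,4-trimethyl-5-oxo-1,3-dioxolan-4-yl]acetic acid | C[C@]1(CC(=O)O)OC(C)(C)OC1=O | intermediate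
8 | (4R)-4-benzyl-1,3-thiazolidine-2-thione | S=C1N[C@H](Cc2ccccc2)CS1 | starting material
9 | (4R)-4-benzyl-3-{2-[(4R)-2,2,4-trimethyl-5-oxo-1,3-dioxolan-4-yl]acetyl}-1,3-thiazolidine-2-thione | C[C@]1(CC(=O)N2[C@H](Cc3ccccc3)CSC2=S)OC(C)(C)OC1=O | intermediate
10 | O-trimethylsilyl ether of 11 (silyl on the C6 oxygen) | S=C1SC[C@@H](Cc2ccccc2)N1C(=O)[C@@H]([C@H](O[Si](C)(C)C)/C=C(C)\CCCCl)[C@@]1(C)OC(C)(C)OC1=O | intermediate
11 | (4R)-4-benzyl-3-{(2S,3R,4Z)-8-chloro-3-hydroxy-5-methyl-2-[(4R)-2,2,4-trimethyl-5-oxo-1,3-dioxolan-4-yl]oct-4-enoyl}-1,3-thiazolidine-2-thione | S=C1SC[C@@H](Cc2ccccc2)N1C(=O)[C@@H]([C@H](O)/C=C(C)\CCCCl)[C@@]1(C)OC(C)(C)OC1=O | intermediate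
12 | (2S,3R,4Z)-8-chloro-3-hydroxy-N-methoxy-N,5-dimethyl-2-[(4R)-2,2,4-trimethyl-5-oxo-1,3-dioxolan-4-yl]oct-4-enamide | CON(C)C(=O)[C@@H]([C@H](O)/C=C(C)\CCCCl)[C@@]1(C)OC(C)(C)OC1=O | intermediate
13 | (5R)-5-[(5S,6R,7Z)-11-chloro-6-hydroxy-8-methyl-4-oxoundeca-1,7-dien-5-yl]-2,2,5-trimethyl-1,3-dioxolan-4-one | C=CCC(=O)[C@@H]([C@H](O)/C=C(C)\CCCCl)[C@@]1(C)OC(C)(C)OC1=O | intermediate
14 | (5R)-5-[(4R,5S,6R,7Z)-11-chloro-4,6-dihydroxy-8-methylundeca-1,7-dien-5-yl]-2,2,5-trimethyl-1,3-dioxolan-4-one | C=CC[C@@H](O)[C@@H]([C@H](O)/C=C(C)\CCCCl)[C@@]1(C)OC(C)(C)OC1=O | intermediate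
15 | (3R,4R,5R)-4-[(1R,2Z)-6-chloro-1-hydroxy-3-methylhex-2-en-1-yl]-3-hydroxy-3-methyl-5-(prop-2-en-1-yl)oxolan-2-one | C=CC[C@H]1OC(=O)[C@](C)(O)[C@@H]1[C@H](O)/C=C(C)\CCCCl | intermediate
16 | (3R,4R,5R)-4-[(1R,2Z)-6-chloro-1-hydroxy-3-methylhex-2-en-1-yl]-3-hydroxy-3-methyl-5-(2-oxopropyl)oxolan-2-one | CC(=O)C[C@H]1OC(=O)[C@](C)(O)[C@@H]1[C@H](O)/C=C(C)\CCCCl | intermediate
17 | (3R,4R,5R)-3-hydroxy-4-[(1R,2Z)-1-hydroxy-6-iodo-3-methylhex-2-en-1-yl]-3-methyl-5-(2-oxopropyl)oxolan-2-one | CC(=O)C[C@H]1OC(=O)[C@](C)(O)[C@@H]1[C@H](O)/C=C(C)\CCCI | intermediate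
18 | {(4Z,6R)-6-hydroxy-6-[(2R,3R,4R)-4-hydroxy-4-methyl-5-oxo-2-(2-oxopropyl)oxolan-3-yl]-4-methylhex-4-en-1-yl}diphenylsulfonium trifluoromethanesulfonate | CC(=O)C[C@H]1OC(=O)[C@](C)(O)[C@@H]1[C@H](O)/C=C(C)\CCC[S+](c1ccccc1)c1ccccc1.[O-]S(=O)(=O)C(F)(F)F | intermediate
19 | sulfonium ylide of 18 (carbanion at C1, next to the diphenylsulfonium group) | CC(=O)C[C@H]1OC(=O)[C@](C)(O)[C@@H]1[C@H](O)/C=C(C)\CC[CH-][S+](c1ccccc1)c1ccccc1 | intermediate
20 | ten-membered betaine: C10 alkoxide of the 8,12-lactone with the diphenylsulfonio group on C1 (4Z; C6 and C11 hydroxyls free) | O[C@@H]1/C=C(C)\CC[C@H]([S+](c2ccccc2)c2ccccc2)[C@]([O-])(C)C[C@H]2OC(=O)[C@](C)(O)[C@H]12 | intermediate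
21 | (1R,6R,7R,8R,10S,11R,4Z)-1,10-epoxy-6,11-dihydroxygermacr-4-en-12,8-olide | O[C@@H]1/C=C(C)\CC[C@H]2O[C@@]2(C)C[C@H]2OC(=O)[C@](C)(O)[C@H]12 | intermediate
22 | (1R,4R,5S,6S,7R,8R,10S,11R)-1,10:4,5-diepoxy-6,11-dihydroxygermacran-12,8-olide | O[C@H]1[C@@H]2[C@@H](C[C@]3(C)O[C@@H]3CC[C@@]3(C)O[C@@H]13)OC(=O)[C@]2(C)O | intermediate
23 | angelic acid [(2Z)-2-methylbut-2-enoic acid] | C/C=C(/C)C(=O)O | starting material
24 | (1R,4R,5S,6S,7S,8R,10S,11R)-6,11-bis(angeloyloxy)-1,10:4,5-diepoxygermacran-12,8-olide | C/C=C(/C)C(=O)O[C@H]1[C@@H]2[C@@H](C[C@]3(C)O[C@@H]3CC[C@@]3(C)O[C@@H]13)OC(=O)[C@]2(C)OC(=O)/C(C)=C\C | target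

**Step count and risks**
Total step count: 16. Longest linear sequence: 14 steps (steps 1–4 and 7–16, from 5-chloropent-1-yne).

Steps most likely to fail:

1. Step 14 (Proposed new method). The ten-membered closure may be outrun by oligomerisation or by Hofmann-type elimination of the sulfonium group, or the ylide may add to the wrong face of the C10 ketone. The fallback makes the same ring bond by ring-closing metathesis, a known way to close germacranolide rings. It sets out from iodide 17: oxidation with Me3NO in DMSO would give keto aldehyde F1; twofold methylenation of aldehyde and ketone (Zn, CH2Br2, TiCl4) would give tetraene F2; second-generation Grubbs catalyst [(H2IMes)(PCy3)Cl2Ru=CHPh] in toluene at 80 °C and 1 mM should close C1=C10 as the Z-trisubstituted olefin in (1(10)Z,4Z)-diene F3; VO(acac)2/t-BuOOH should then epoxidise C4=C5 syn to the C6 hydroxyl to give 4,5-epoxide F4; and m-CPBA should epoxidise C1=C10 from the ring periphery, which brings the route back at diepoxide 22.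

2. Step 16. Acylation may stall at the tertiary C11 hydroxyl, or the angeloyl unit may isomerise to tigloyl under the basic conditions. The fallback builds the Z-olefins on the esters instead. It sets out from diol 22: acylation with 2-[bis(2,2,2-trifluoroethoxy)phosphoryl]propanoic acid (DCC, DMAP, CH2Cl2) would give bis(phosphonate) F5, and a twofold Still–Gennari olefination with acetaldehyde (KN(SiMe3)2, 18-crown-6, THF, −78 °C) should give target 24 directly.

3. Step 7. Soft enolisation of the β-branched acyl thione may be too slow, the Z-enal may isomerise during the long reaction, or the anti-selectivity may erode in the open transition state. The fallback forms the C6–C7 bond through the chelated magnesium enolate of an oxazolidinone imide. It sets out from acid 7: coupling with (4S)-4-benzyl-1,3-oxazolidin-2-one (t-BuCOCl, Et3N, LiCl, THF) would give imide F6; the MgCl2/Et3N/Me3SiCl anti-aldol with 5 (chelated boat transition state, hence the enantiomeric auxiliary) would give silyl ether F7 and, after TFA/MeOH, adduct F8; AlMe3/MeONHMe·HCl transamidation brings the route back at Weinreb amide 12.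

**Further compounds**
F1 | step 14 | (3R,4R,5R)-3-hydroxy-4-[(1R,2Z)-1-hydroxy-3-methyl-6-oxohex-2-en-1-yl]-3-methyl-5-(2-oxopropyl)oxolan-2-one | CC(=O)C[C@H]1OC(=O)[C@](C)(O)[C@@H]1[C@H](O)/C=C(C)\CCC=O
F2 | step 14 | (3R,4R,5R)-3-hydroxy-4-[(1R,2Z)-1-hydroxy-3-methylhepta-2,6-dien-1-yl]-3-methyl-5-(2-methylprop-2-en-1-yl)oxolan-2-one | C=C(C)C[C@H]1OC(=O)[C@](C)(O)[C@@H]1[C@H](O)/C=C(C)\CCC=C
F3 | step 14 | (1(10)Z,4Z,6R,7R,8R,11R)-6,11-dihydroxygermacra-1(10),4-dien-12,8-olide | O[C@@H]1/C=C(C)\CC/C=C(C)\C[C@H]2OC(=O)[C@](C)(O)[C@H]12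
F4 | step 14 | (1(10)Z,4R,5S,6S,7R,8R,11R)-4,5-epoxy-6,11-dihydroxygermacr-1(10)-en-12,8-olide | O[C@H]1[C@@H]2[C@@H](C/C(C)=C\CC[C@@]3(C)O[C@@H]13)OC(=O)[C@]2(C)O
F5 | step 16 | 6,11-bis{2-[bis(2,2,2-trifluoroethoxy)phosphoryl]propanoyl} ester of 22 | CC(C(=O)O[C@H]1[C@@H]2[C@@H](C[C@]3(C)O[C@@H]3CC[C@@]3(C)O[C@@H]13)OC(=O)[C@]2(C)OC(=O)C(C)P(=O)(OCC(F)(F)F)OCC(F)(F)F)P(=O)(OCC(F)(F)F)OCC(F)(F)F
F6 | step 7 | (4S)-4-benzyl-3-{2-[(4R)-2,2,4-trimethyl-5-oxo-1,3-dioxolan-4-yl]acetyl}-1,3-oxazolidin-2-one | C[C@]1(CC(=O)N2[C@@H](Cc3ccccc3)COC2=O)OC(C)(C)OC1=O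
F7 | step 7 | O-trimethylsilyl ether of F8 | O=C1OC[C@H](Cc2ccccc2)N1C(=O)[C@@H]([C@H](O[Si](C)(C)C)/C=C(C)\CCCCl)[C@@]1(C)OC(C)(C)OC1=O
F8 | step 7 | (4S)-4-benzyl-3-{(2S,3R,4Z)-8-chloro-3-hydroxy-5-methyl-2-[(4R)-2,2,4-trimethyl-5-oxo-1,3-dioxolan-4-yl]oct-4-enoyl}-1,3-oxazolidin-2-one | O=C1OC[C@H](Cc2ccccc2)N1C(=O)[C@@H]([C@H](O)/C=C(C)\CCCCl)[C@@]1(C)OC(C)(C)OC1=O
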